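## Retrosynthetic overview

1. Target ⇐ O1/O7 bis-isovalerylation of a lactol ⇐ O10/O11 bis-acetylation ⇐ DIBAL reduction of the C11 methyl ester. The ester is kept until late so the C3=C4 enol ether stays electron-poor during the oxidations.
2. Δ5,6 alkene and 7β-OH ⇐ singlet-oxygen (Schenck) ene reaction on a Δ6,7-8α-ol, removing H-5β suprafacially.
3. Δ6,7-8α-ol ⇐ anti-Markovnikov-free hydroxyselenation of the genipin Δ7,8 alkene, then selenoxide syn-elimination.
4. No ring is formed: the cyclopenta[c]pyran core, C1 and C9 come intact from (+)-genipin. C5-H relays its configuration to C7 and is then destroyed.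

Assumption: genipin (a bulk commercial iridoid aglycone) is an acceptable chiral-pool starting material; natural valtrate is deliberately not used, because its acetolysis would be a one-step relay rather than a synthesis.

Convention: iridoid numbering (C1, O2, C3–C9, C10 on C8, C11 on C4); β = the face of H-9. The target is 1β,7β-di-O-isovaleryl, 8α-OH, 8β-CH2OAc, 9β-H = (1S,6S,7R,7aS) in cyclopenta[c]pyran numbering.

This route is a proposal built from analogy, not a reported synthesis; none of the steps has been run on these substrates.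

## Route

**Step 1**
Reactants: 1, (+)-genipin
Product: 2, 1β,10-bis-O-TBS-genipin
Conditions: TBSCl (2.5 equiv), imidazole, cat. DMAP, DMF, 0 °C → rt
Reagents that add atoms: tert-butyldimethylsilyl chloride, CC(C)(C)[Si](C)(C)Cl
Why: Exhaustive silylation of the primary allylic OH and the lactol OH with retention of genipin's 1β anomer; any 1α silyl acetal converges later because C1 is reset at the lactol stage (step 8).

**Step 2**
Reactants: 2
Product: 3, 1β-O-TBS-genipin (free 10-OH)
Conditions: AcOH/THF/H2O (3:1:1), rt
Reagents that add atoms: none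
Why: Selective acidic desilylation; the unhindered primary allylic silyl ether cleaves much faster than the secondary, electron-poor anomeric silyl acetal, and no alcohol is present to exchange at C1.

**Step 3**
Reactants: 3
Product: 4, the 7β-phenylselanyl-8α,10-diol (C5-H, C6-H2 intact)
Conditions: N-(phenylseleno)phthalimide (1.2 equiv), H2O (5 equiv), cat. CSA, CH2Cl2, rt
Reagents that add atoms: N-(phenylseleno)phthalimide, O=C1c2ccccc2C(=O)N1[Se]c1ccccc1 (PhSe); water, O (OH)
Why: Hydroxyselenation (oxyselenenylation): the seleniranium forms on the convex β face of the cis-fused bicycle and water opens it anti at the tertiary C8, setting 8α-OH and 7β-SePh. The enol ether is inert because of the C4 ester.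

**Step 4**
Reactants: 4
Product: 5, the Δ6,7-8α,10-diol (H-5β retained)
Conditions: 30% H2O2, pyridine, THF, 0 °C → rt
Reagents that add atoms: none
Why: Selenoxide syn-elimination; the only syn β-hydrogen is on C6 (C8 is quaternary), so the alkene forms regiospecifically at C6=C7 and C8 is untouched.

**Step 5**
Reactants: 5
Product: 6, the Δ3,4/Δ5,6-diene ester with 7β-OH, 8α-OH and 10-OH (via the 7β-hydroperoxide)
Conditions: O2, TPP (cat.), white LED, CH2Cl2, −20 → 0 °C; then PPh3
Reagents that add atoms: dioxygen, O=O (one O retained after PPh3 reduction)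
Why: Schenck ene reaction: H-5 is the only allylic hydrogen of the C6=C7 alkene, so oxygen must bond to C7 with the double bond moving to C5=C6. The reaction is suprafacial, so oxygen arrives on the face of H-5β and gives 7β-OOH, trans to 8α-OH.

**Step 6**
Reactants: 6
Product: 7, the 7β,8α,10,11-tetraol (1β-OTBS)
Conditions: DIBAL-H (7 equiv), CH2Cl2/THF, −78 → −30 °C; Rochelle salt workup
Reagents that add atoms: none
Why: 1,2-Reduction of the vinylogous-carbonate ester to the C11 allylic alcohol; the silyl acetal, the alkenes and all stereocenters are untouched, and the workup is non-acidic for the now electron-rich dienol ether.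

**Step 7**
Reactants: 7; 8, acetyl chloride
Product: 9, the 10,11-di-O-acetate (7β-OH, 8α-OH free, 1β-OTBS)
Conditions: AcCl (2.2 equiv), 2,4,6-collidine, CH2Cl2, −78 °C
Reagents that add atoms: acetyl chloride, CC(=O)Cl
Why: Selective acetylation of primary alcohols (AcCl/collidine); the two primary OH groups react well ahead of the hindered secondary 7-OH, which sits next to a quaternary carbon, and the tertiary 8-OH.

**Step 8**
Reactants: 9
Product: 10, the 1β-lactol (1-OH, 7β-OH, 8α-OH; 10,11-di-OAc)
Conditions: TBAF/AcOH (1:1, 1.2 equiv), THF, 0 °C; crude used directly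
Reagents that add atoms: none
Why: Buffered fluoride cleavage of the anomeric silyl ether; the AcOH buffer suppresses acetyl migration and base-induced elimination.

**Step 9**
Reactants: 10; 11, isovaleric anhydride
Product: 12, 10-acetoxyvaltrathydrin (target)
Conditions: isovaleric anhydride (3 equiv), pyridine, cat. DMAP, CH2Cl2, −20 → 0 °C
Reagents that add atoms: isovaleric anhydride, CC(C)CC(=O)OC(=O)CC(C)C
Why: Acylation of the lactol OH and the secondary allylic 7-OH while the hindered tertiary 8-OH stays free; the lactol is expected to sit, as genipin does, as the equatorial 1β-OH anomer (H-1/H-9 trans) and to be esterified with retention, giving 1S.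

## Compound list

1 | (+)-genipin, methyl (1R,4aS,7aS)-1-hydroxy-7-(hydroxymethyl)-1,4a,5,7a-tetrahydrocyclopenta[c]pyran-4-carboxylate | COC(=O)C1=CO[C@@H](O)[C@@H]2C(CO)=CC[C@H]12 | starting material

2 | methyl (1S,4aS,7aS)-1-(TBSO)-7-(TBSOCH2)-1,4a,5,7a-tetrahydrocyclopenta[c]pyran-4-carboxylate | COC(=O)C1=CO[C@@H](O[Si](C)(C)C(C)(C)C)[C@@H]2C(CO[Si](C)(C)C(C)(C)C)=CC[C@H]12 | intermediate

3 | methyl (1S,4aS,7aS)-1-(TBSO)-7-(hydroxymethyl)-1,4a,5,7a-tetrahydrocyclopenta[c]pyran-4-carboxylate | COC(=O)C1=CO[C@@H](O[Si](C)(C)C(C)(C)C)[C@@H]2C(CO)=CC[C@H]12 | intermediate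

4 | methyl (1S,4aS,6S,7R,7aS)-1-(TBSO)-7-hydroxy-7-(hydroxymethyl)-6-(phenylselanyl)-1,4a,5,6,7,7a-hexahydrocyclopenta[c]pyran-4-carboxylate | COC(=O)C1=CO[C@@H](O[Si](C)(C)C(C)(C)C)[C@@H]2[C@@](O)(CO)[C@@H]([Se]c3ccccc3)C[C@H]12 | intermediate

5 | methyl (1S,4aS,7R,7aS)-1-(TBSO)-7-hydroxy-7-(hydroxymethyl)-1,4a,7,7a-tetrahydrocyclopenta[c]pyran-4-carboxylate | COC(=O)C1=CO[C@@H](O[Si](C)(C)C(C)(C)C)[C@@H]2[C@@](O)(CO)C=C[C@H]12 | intermediate

6 | methyl (1S,6S,7R,7aS)-1-(TBSO)-6,7-dihydroxy-7-(hydroxymethyl)-1,6,7,7a-tetrahydrocyclopenta[c]pyran-4-carboxylate | COC(=O)C1=CO[C@@H](O[Si](C)(C)C(C)(C)C)[C@@H]2[C@@](O)(CO)[C@@H](O)C=C12 | intermediate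

7 | (1S,6S,7R,7aS)-1-(TBSO)-4,7-bis(hydroxymethyl)-1,6,7,7a-tetrahydrocyclopenta[c]pyran-6,7-diol | OCC1=CO[C@@H](O[Si](C)(C)C(C)(C)C)[C@@H]2[C@@](O)(CO)[C@@H](O)C=C12 | intermediate

8 | acetyl chloride | CC(=O)Cl | starting material

9 | (1S,6S,7R,7aS)-4,7-bis(acetoxymethyl)-1-(TBSO)-1,6,7,7a-tetrahydrocyclopenta[c]pyran-6,7-diol | CC(=O)OCC1=CO[C@@H](O[Si](C)(C)C(C)(C)C)[C@@H]2[C@@](O)(COC(C)=O)[C@@H](O)C=C12 | intermediate

10 | (1R,6S,7R,7aS)-4,7-bis(acetoxymethyl)-1,6,7,7a-tetrahydrocyclopenta[c]pyran-1,6,7-triol (1β-lactol) | CC(=O)OCC1=CO[C@@H](O)[C@@H]2[C@@](O)(COC(C)=O)[C@@H](O)C=C12 | intermediate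

11 | isovaleric (3-methylbutanoic) anhydride | CC(C)CC(=O)OC(=O)CC(C)C | starting material

12 | 10-acetoxyvaltrathydrin, (1S,6S,7R,7aS)-4,7-bis(acetoxymethyl)-7-hydroxy-1,6-bis(3-methylbutanoyloxy)-1,6,7,7a-tetrahydrocyclopenta[c]pyran | CC(=O)OCC1=CO[C@@H](OC(=O)CC(C)C)[C@H]2C1=C[C@H](OC(=O)CC(C)C)[C@]2(O)COC(C)=O | target

## Summary

Total steps: 9. Longest linear sequence: 9 (fully linear from genipin).

Steps most likely to fail, with fallbacks:

1. **Step 3 (hydroxyselenation).** The risk is regiochemistry and facial selectivity, since the allylic C10 oxygen works against Markovnikov opening. Fallback: make the bromohydrin (NBS/H2O) and close it with base; either regioisomer gives the same 7α,8α-epoxide. Open that at the secondary C7 with PhSeNa (SN2, inversion) to reach 4 unambiguously.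

2. **Step 5 (singlet-oxygen ene).** The cis-disubstituted cyclopentene may react slowly, and the enol ether may compete. Fallback: drop the ene reaction. Open the 7α,8α-epoxide at C7 with an oxygen nucleophile, oxidise C7 to the ketone, run a Saegusa–Ito dehydrogenation to the Δ5-7-one (push-pull dienone), then use an 8α-OH-directed Me4NBH(OAc)3 reduction to deliver hydride on the α face and give 7β-OH.

3. **Steps 8–9 (free lactol of the electron-rich dienol ether, then acylation).** The lactol may ring-open or aromatise to baldrinal-type products, and the C1 anomer ratio is not guaranteed. Fallback: change the C11 endgame. Oxidise C11 to the aldehyde (vinylogous formate, MnO2) before unveiling the lactol, so desilylation and O1/O7 isovalerylation happen on a deactivated, genipin-like lactol. Finish with a Luche reduction of the aldehyde and O11 acetylation.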